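## Retrosynthetic overview

1. Target 16 ⇐ silyl ether 15 (the side-chain tertiary alcohol is carried as its TBS ether).
2. Ring B (O4″–C4″=C3″–C1′–C3–C4) and all three stereocentres: inverse-demand oxa-Diels–Alder reaction of the 3-alkylidene-quinoline-2,4-dione 14 (from carbinol 11) with the C3=C4 bond of 2H-pyran 13, forming C1′–C3 and O4″–C4.
3. Ring A (O1–C2Me2–C3–C4–C4a=C10b) is not made as a pyran. In the same flask it grows from the dihydrofuran ring of 5 (O1–C2Me2–C3–C3a=C9b, CH2X on C3) by a 1,2-shift of C3a from C3 to the exocyclic CH2.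
4. Enabling feature: the enol-ether bond C3a=C9b of the 4-alkoxy-2-quinolone is homoallylic to CH2–X, so ionisation is assisted. The resulting dienol ether O1–C10b=C4a–C4=C3 is nucleophilic at C3 and cation-stabilising at C4, which is the C–C/C–O pattern ring A carries in the target.
5. Ring order: dihydrofuran (step 1), then ring A by expansion and ring B by cycloaddition (step 7). 5 comes from 1 and prenyl acetate; 11 comes from 1 and 3-hydroxy-3-methylbutanoic acid.

Key step: step 7

Locants: ring A as in pyrano[3,2-c]quinolin-5-one (O1, C2, C3, C4, C4a, C10b); the second quinolinone is double-primed; C1′ is the side-chain methine; dihydrofurans as in furo[3,2-c]quinolin-4-one (O1, C2, C3, C3a, C9b).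

Assumption: the facial bias of the scandium–N,N′-dioxide complex toward 14 cannot be assigned in advance; the ligand antipode that leaves the Si face of C-1′ open is to be identified in a first run and then used.

## Route

Step 1
Reactants: 1 4-hydroxy-1-methylquinolin-2(1H)-one; 2 3-methylbut-2-en-1-yl acetate (prenyl acetate)
Product: 3 (±)-(2,2,5-trimethyl-4-oxo-2,3,4,5-tetrahydrofuro[3,2-c]quinolin-3-yl)methyl acetate
Conditions: CAN (2.2 equiv), NaHCO3, MeCN, 0 °C → rt
Reagents that add atoms: none
Why: Cerium(IV)-mediated oxidative [3+2] cycloaddition of a cyclic 1,3-dicarbonyl compound with an alkene, a known route to dihydrofuro[3,2-c]quinolin-4-ones: the C3 radical of 1 should add to the less substituted alkene carbon and the tertiary centre, after oxidation, should be captured by O4, which puts CMe2 on oxygen and CH2OAc on C3; the new stereocentre is formed as a racemate on purpose, since step 7 erases it.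

Step 2
Reactants: 3 dihydrofuran acetate
Product: 4 (±)-3-(hydroxymethyl)-2,2,5-trimethyl-2,3-dihydrofuro[3,2-c]quinolin-4(5H)-one
Conditions: K2CO3 (0.2 equiv), MeOH, rt
Reagents that add atoms: none
Why: Zemplén-type transesterification of a primary acetate, which should leave the lactam and the aryl ether untouched.

Step 3
Reactants: 4 dihydrofuran alcohol
Product: 5 (±)-(2,2,5-trimethyl-4-oxo-2,3,4,5-tetrahydrofuro[3,2-c]quinolin-3-yl)methyl 2,2,2-trichloroacetimidate
Conditions: Cl3CCN (1.5 equiv), DBU (10 mol %), CH2Cl2, 0 °C
Reagents that add atoms: trichloroacetonitrile ClC(Cl)(Cl)C#N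
Why: Base-catalysed addition of a primary alcohol to trichloroacetonitrile, which turns the hydroxyl into a leaving group that a Lewis acid can activate without a stoichiometric strong acid.

Step 4
Reactants: 6 3-hydroxy-3-methylbutanoic acid
Product: 8 3-[(tert-butyldimethylsilyl)oxy]-3-methylbutanoic acid, via bis-silylated ester 7 (not isolated)
Conditions: TBSOTf (2.3 equiv), 2,6-lutidine, CH2Cl2, 0 °C; then AcOH–H2O–THF, rt
Reagents that add atoms: tert-butyldimethylsilyl triflate CC(C)(C)[Si](C)(C)OS(=O)(=O)C(F)(F)F
Why: Silylation of both hydroxyl functions with the silyl triflate followed by selective hydrolysis of the labile silyl ester, which should leave the tertiary TBS ether in place; no stereocentre is formed.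

Step 5
Reactants: 1 4-hydroxy-1-methylquinolin-2(1H)-one; 8 TBS-protected acid
Product: 10 3-{3-[(tert-butyldimethylsilyl)oxy]-3-methylbutanoyl}-4-hydroxy-1-methylquinolin-2(1H)-one, via O-acyl ester 9 (not isolated)
Conditions: DCC (1.1 equiv), DMAP (1.2 equiv), CH2Cl2, rt
Reagents that add atoms: none
Why: Steglich-type O-acylation followed by DMAP-mediated O→C acyl migration (Fries-type), the standard entry to 3-acyl-4-hydroxyquinolin-2-ones, driven by the chelated enol of the product; no stereocentre is formed.

Step 6
Reactants: 10 3-acyl-4-hydroxyquinolinone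
Product: 11 (±)-3-{3-[(tert-butyldimethylsilyl)oxy]-1-hydroxy-3-methylbutyl}-4-hydroxy-1-methylquinolin-2(1H)-one
Conditions: NaBH4, MeOH–THF, −20 °C
Reagents that add atoms: none
Why: Borohydride reduction of the 3-acyl ketone to the secondary carbinol at low temperature, where loss of water to the quinone methide should be slow; the carbinol centre is racemic and is erased in step 7.

Step 7
Reactants: 5 dihydrofuran trichloroacetimidate (1.3 equiv); 11 carbinol (added over 6 h)
Product: 15 TBS-protected adduct (3R,4S,1′R), via spirocyclopropyl oxocarbenium ion 12 (not isolated), via N-methylflindersine 13 (not isolated), via 3-alkylidenequinoline-2,4-dione 14 (not isolated)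
Conditions: Sc(OTf)3 (10 mol %), chiral N,N′-dioxide ligand from pipecolic acid and 2,6-diisopropylaniline (11 mol %), 2,6-di-tert-butyl-4-methylpyridine (20 mol %), 4 Å MS, CH2Cl2, 0 → 30 °C
Reagents that add atoms: none
Why: Proposed new method: the scandium complex is proposed to do three things in one flask: it activates the imidate of 5, whose C–O bond ionises with participation of the homoallylic enol-ether bond C3a=C9b (3-exo attack of C3a on the CH2, a neophyl-type 1,2-shift) to give ion 12, which opens at the C3a–C3 bond with loss of a proton so that the exocyclic CH2 enters the ring and the dihydrofuran becomes the 2H-pyran of 13; it dehydrates 11 to heterodiene 14, held through its two carbonyl oxygens; and it steers the inverse-electron-demand oxa-Diels–Alder reaction of 14 (O4″=C4″–C3″=C1′) with the C3=C4 bond of 13. The closest known reaction types are the aryl-assisted solvolytic ring expansion of 3-(sulfonyloxymethyl)-2,3-dihydrobenzofurans to 2H-chromenes, the Lewis-acid generation of ortho-quinone methides from ortho-hydroxybenzyl alcohols under chiral N,N′-dioxide–Sc(III) control, and the domino Knoevenagel/hetero-Diels–Alder reaction of 4-hydroxyquinolinones; their combination with a pyran dienophile released in situ is new. Ring A is closed by ring expansion (five to six atoms) and ring B by [4+2] cycloaddition (a 6-exo-trig closure by oxygen in the stepwise limit). C-1′ (R) is set by the ligand, which should leave the Si face of C-1′ of 14 open; C-3 (R) and C-4 (S) follow from suprafacial addition to the cis ring alkene (H-3/H-4 cis) and from the exo position of the pyran ring, which keeps CMe2 away from the dione (H-3/H-1′ trans). The step needs regioselectivity (C-3 to C-1′, O-4″ to C-4), which the dienol-ether polarisation O1–C10b=C4a–C4=C3 of 13 and the higher reactivity of the C4″ ketone over the C2″ lactam carbonyl should secure, and cross- over homo-dimerisation, which the slow release of 13 and the slow addition of 11 should secure. The stereocentres of racemic 5 and 11 are erased in 13 and 14, so the step is stereoconvergent.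

Step 8
Reactants: 15 TBS-protected adduct
Product: 16 target CNP0202276.1
Conditions: HF·pyridine, pyridine, THF, 0 °C → rt
Reagents that add atoms: none
Why: Fluoride-induced cleavage of the tertiary silyl ether under pyridine-buffered conditions that should not ionise the benzylic C4–O4″ bond or the tertiary alcohol; the three stereocentres are not touched.

## Compound list

1 | 4-hydroxy-1-methylquinolin-2(1H)-one | Cn1c(=O)cc(O)c2ccccc21 | starting material
2 | 3-methylbut-2-en-1-yl acetate (prenyl acetate) | CC(C)=CCOC(C)=O | starting material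
3 | (±)-(2,2,5-trimethyl-4-oxo-2,3,4,5-tetrahydrofuro[3,2-c]quinolin-3-yl)methyl acetate (racemic at C3) | Cn1c(=O)c2c(c3ccccc31)OC(C)(C)C2COC(C)=O | intermediate
4 | (±)-3-(hydroxymethyl)-2,2,5-trimethyl-2,3-dihydrofuro[3,2-c]quinolin-4(5H)-one (racemic at C3) | Cn1c(=O)c2c(c3ccccc31)OC(C)(C)C2CO | intermediate
5 | (±)-(2,2,5-trimethyl-4-oxo-2,3,4,5-tetrahydrofuro[3,2-c]quinolin-3-yl)methyl 2,2,2-trichloroacetimidate (racemic at C3) | Cn1c(=O)c2c(c3ccccc31)OC(C)(C)C2COC(=N)C(Cl)(Cl)Cl | intermediate
6 | 3-hydroxy-3-methylbutanoic acid | CC(C)(O)CC(=O)O | starting material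
7 | tert-butyldimethylsilyl 3-[(tert-butyldimethylsilyl)oxy]-3-methylbutanoate | CC(C)(CC(=O)O[Si](C)(C)C(C)(C)C)O[Si](C)(C)C(C)(C)C | intermediate (not isolated)
8 | 3-[(tert-butyldimethylsilyl)oxy]-3-methylbutanoic acid | CC(C)(CC(=O)O)O[Si](C)(C)C(C)(C)C | intermediate
9 | 1-methyl-2-oxo-1,2-dihydroquinolin-4-yl 3-[(tert-butyldimethylsilyl)oxy]-3-methylbutanoate | Cn1c(=O)cc(OC(=O)CC(C)(C)O[Si](C)(C)C(C)(C)C)c2ccccc21 | intermediate (not isolated)
10 | 3-{3-[(tert-butyldimethylsilyl)oxy]-3-methylbutanoyl}-4-hydroxy-1-methylquinolin-2(1H)-one | Cn1c(=O)c(C(=O)CC(C)(C)O[Si](C)(C)C(C)(C)C)c(O)c2ccccc21 | intermediate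
11 | (±)-3-{3-[(tert-butyldimethylsilyl)oxy]-1-hydroxy-3-methylbutyl}-4-hydroxy-1-methylquinolin-2(1H)-one (racemic at C1′) | Cn1c(=O)c(C(O)CC(C)(C)O[Si](C)(C)C(C)(C)C)c(O)c2ccccc21 | intermediate
12 | spirocyclopropyl oxocarbenium ion formed from 5 on ionisation (cyclopropane C3a–CH2–C3; O1=C9b oxocarbenium) | CN1C(=O)C23CC2C(C)(C)[O+]=C3c2ccccc21 | intermediate (not isolated)
13 | 2,2,6-trimethyl-2H-pyrano[3,2-c]quinolin-5(6H)-one (N-methylflindersine) | Cn1c(=O)c2c(c3ccccc31)OC(C)(C)C=C2 | intermediate (not isolated)
14 | (Z)-3-{3-[(tert-butyldimethylsilyl)oxy]-3-methylbutylidene}-1-methylquinoline-2,4(1H,3H)-dione (side chain anti to the C4 carbonyl) | CN1C(=O)/C(=C\CC(C)(C)O[Si](C)(C)C(C)(C)C)C(=O)c2ccccc21 | intermediate (not isolated)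
15 | tert-butyldimethylsilyl ether of 16: ring A = 2,2,6-trimethyl-3,4-dihydro-2H-pyrano[3,2-c]quinolin-5(6H)-one; (3R)-C3 bonded to (1′R)-C1′, which carries H, CH2CMe2OTBS and C3″ of a 1-methyl-2-oxoquinoline unit; (4S)-C4 bonded to O4″ of that unit; H-3/H-4 cis, H-3/H-1′ trans | Cn1c(=O)c2c(c3ccccc31)OC(C)(C)[C@H]1[C@@H]2Oc2c(c(=O)n(C)c3ccccc23)[C@@H]1CC(C)(C)O[Si](C)(C)C(C)(C)C | intermediate
16 | CNP0202276.1: as 15 with a free 2-hydroxy-2-methylpropyl group on C1′; (3R,4S,1′R) | Cn1c(=O)c2c(c3ccccc31)OC(C)(C)[C@H]1[C@@H]2Oc2c(c(=O)n(C)c3ccccc23)[C@@H]1CC(C)(C)O | target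

## Step count and risks

Total steps: 8. Longest linear sequence: 5 steps (6 → 8 → 10 → 11 → 15 → 16, or 1 → 3 → 4 → 5 → 15 → 16).

**Step 7 (Proposed new method).** What may go wrong:
- capture of ion 12 by the departing imidate instead of eliminative ring opening, so that 13 is not released;
- hydrolysis of the imidate by the water set free from 11;
- self-condensation of the heterodiene;
- insufficient facial or exo/endo selectivity.

Fallback, setting out from 4 and 11 and returning at 15: the two events are separated and run with known chemistry. Alcohol 4 is converted into its methanesulfonate F1 (MsCl, Et3N, CH2Cl2, 0 °C). F1 is solvolysed under buffered conditions (2,6-lutidine, (CF3)2CHOH, 60 °C), which should give N-methylflindersine 13 as an isolated compound by the same aryl-assisted 1,2-shift. 13 and 11 are then heated without a catalyst (toluene, 4 Å MS, 90 °C), the thermal inverse-demand hetero-Diels–Alder mode by which alkaloids of this class dimerise. This should give 15 together with its enantiomer, the (3S,4R,1′S)-silyl ether F2. The two are separated by preparative chromatography on a chiral stationary phase, and the route continues from 15.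

**Step 6.** What may go wrong: loss of water from the carbinol to the quinone methide during reduction, followed by conjugate hydride addition (over-reduction to the 3-alkyl compound), or dehydration and self-condensation on work-up.

Fallback, setting out from 8 and returning at 15: acid 8 is reduced to 3-[(tert-butyldimethylsilyl)oxy]-3-methylbutan-1-ol F3 (BH3·SMe2, THF; MeOH quench). F3 is oxidised to 3-[(tert-butyldimethylsilyl)oxy]-3-methylbutanal F4 (Dess–Martin periodinane, CH2Cl2). In step 7, 1 (added slowly) and F4 take the place of 11, so that 14 is formed at the scandium centre by Knoevenagel condensation instead of by dehydration of a carbinol. The route is rejoined at 15.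

**Step 1.** What may go wrong: ring closure through the lactam oxygen O2 instead of O4 (linear instead of angular dihydrofuran), or capture of the tertiary cation by acetate or nitrate instead of the enol oxygen.

Fallback, setting out from 1 and returning at 3: 1 is converted into 3-diazo-1-methylquinoline-2,4(1H,3H)-dione F5 by diazo transfer (4-acetamidobenzenesulfonyl azide, Et3N, MeCN). F5 is decomposed with Rh2(OAc)4 in the presence of prenyl acetate 2 (fluorobenzene, 60 °C). The rhodium carbenoid should add to the alkene and close through O4 at the tertiary carbon (formal [3+2] cycloaddition), giving 3 without a one-electron oxidant.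

Further compounds
F1 | step 7 | (±)-(2,2,5-trimethyl-4-oxo-2,3,4,5-tetrahydrofuro[3,2-c]quinolin-3-yl)methyl methanesulfonate | Cn1c(=O)c2c(c3ccccc31)OC(C)(C)C2COS(C)(=O)=O
F2 | step 7 | enantiomer of 15, the (3S,4R,1′S)-silyl ether | Cn1c(=O)c2c(c3ccccc31)OC(C)(C)[C@@H]1[C@H]2Oc2c(c(=O)n(C)c3ccccc23)[C@H]1CC(C)(C)O[Si](C)(C)C(C)(C)C
F3 | step 6 | 3-[(tert-butyldimethylsilyl)oxy]-3-methylbutan-1-ol | CC(C)(CCO)O[Si](C)(C)C(C)(C)C
F4 | step 6 | 3-[(tert-butyldimethylsilyl)oxy]-3-methylbutanal | CC(C)(CC=O)O[Si](C)(C)C(C)(C)C
F5 | step 1 | 3-diazo-1-methylquinoline-2,4(1H,3H)-dione | CN1C(=O)C(=[N+]=[N-])C(=O)c2ccccc21
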